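**Retrosynthetic overview**

1. The C3 ester is made last, from the bicyclic allylic alcohol and (2E,4E,6S)-6-methylocta-2,4-dienoic acid; the acid comes from (S)-2-methylbutan-1-ol by oxidation and vinylogous Horner–Wadsworth–Emmons olefination.
2. The C7 isopropylidene comes from an acetone aldol and dehydration at C7, after 1,4-reduction of the C6=C7 enone of a cross-conjugated trienone.
3. Ring A (C1–C2–C3–C4–C5–C10) is closed by forming C1–C10 in an intramolecular Heck reaction of a Z-iodoalkene. The strategy rests on quaternary C5 of ring B: while ring B is a 4,4-disubstituted cyclohexa-2,5-dienone, C5 is a prochiral centre and the two enone arms (C6=C7 and C9=C10, either side of the C8 ketone) are diastereotopic. The C3 and C4 centres of the tether select one arm and so create C5.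
4. Ring B comes from Robinson annulation of an α-methyl aldehyde with methyl vinyl ketone, then dehydrogenation. C3 and C4 are set together by anti-crotylboration of 3-(trimethylsilyl)propynal; the vinyl group is converted to the α-methyl aldehyde by Wacker oxidation and one-carbon homologation.
5. Ring order: ring B first (steps 6 and 7), ring A second (step 10).

Key step: step 10

Remark: atom labels C1–C10 are eremophilane positions (C3 carbinol carbon, C4 methyl-bearing CH, C5 quaternary carbon, C7 isopropylidene carbon, C8 ketone) and are kept for the open-chain intermediates.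

**Route**

Step 1
Reactants: 1 3-(trimethylsilyl)prop-2-ynal; 2 (E)-but-2-ene
Product: 3 (3R,4R)-4-methyl-1-(trimethylsilyl)hex-5-en-1-yn-3-ol
Conditions: 2 (excess), KOt-Bu, n-BuLi, THF, −78 → −45 °C; (+)-Ipc2BOMe [from (−)-α-pinene], −78 °C; BF3·OEt2; then 1, −78 °C; NaBO3·4H2O, THF/H2O, rt
Reagents that add atoms: none
Why: Brown crotylboration, in which the (E)-crotylborane adds through a closed chair (Zimmerman–Traxler) transition state so that the E geometry gives the 3,4-anti pair, and the isopinocampheyl groups derived from (−)-α-pinene direct attack to the Re face of the ynal, setting 3R and 4R together.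

Step 2
Reactants: 3 (3R,4R)-4-methyl-1-(trimethylsilyl)hex-5-en-1-yn-3-ol
Product: 4 tert-butyl(dimethyl){[(3R,4R)-4-methyl-1-(trimethylsilyl)hex-5-en-1-yn-3-yl]oxy}silane
Conditions: TBSCl, imidazole, DMF, rt
Reagents that add atoms: tert-butyldimethylsilyl chloride, CC(C)(C)[Si](C)(C)Cl
Why: Imidazole-promoted O-silylation of a secondary propargylic alcohol, which touches no stereocentre.

Step 3
Reactants: 4 tert-butyl(dimethyl){[(3R,4R)-4-methyl-1-(trimethylsilyl)hex-5-en-1-yn-3-yl]oxy}silane
Product: 5 (3S,4R)-4-{[tert-butyl(dimethyl)silyl]oxy}-3-methyl-6-(trimethylsilyl)hex-5-yn-2-one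
Conditions: PdCl2 (10 mol %), CuCl (1 equiv), O2 (1 atm), DMF/H2O 7:1, rt
Reagents that add atoms: water, O
Why: Tsuji–Wacker oxidation, in which divalent palladium effects Markovnikov hydroxypalladation of the monosubstituted alkene to give the methyl ketone, while the silyl-capped internal alkyne and the silyl ether are spectators and the near-neutral medium should leave the new α-centre (C4) intact (the descriptor changes to 3S only through priority).

Step 4
Reactants: 5 (3S,4R)-4-{[tert-butyl(dimethyl)silyl]oxy}-3-methyl-6-(trimethylsilyl)hex-5-yn-2-one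
Product: 6 tert-butyl{[(3R,4R)-6-methoxy-4,5-dimethyl-1-(trimethylsilyl)hex-5-en-1-yn-3-yl]oxy}dimethylsilane (E/Z mixture)
Conditions: Ph3P(CH2OMe)Cl (2.5 equiv), KN(SiMe3)2 (2.3 equiv), THF, 0 °C; then 5, −78 → 0 °C
Reagents that add atoms: (methoxymethyl)triphenylphosphonium chloride, COC[P+](c1ccccc1)(c1ccccc1)c1ccccc1.[Cl-]
Why: Wittig methoxymethylenation of the methyl ketone, run cold with the phosphonium salt in excess over the amide base so that carbonyl addition should outpace enolisation toward C4 and the 3,4-anti pair is kept; the enol ether geometry is irrelevant.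

Step 5
Reactants: 6 tert-butyl{[(3R,4R)-6-methoxy-4,5-dimethyl-1-(trimethylsilyl)hex-5-en-1-yn-3-yl]oxy}dimethylsilane
Product: 7 (3R,4R)-4-{[tert-butyl(dimethyl)silyl]oxy}-2,3-dimethyl-6-(trimethylsilyl)hex-5-ynal (both C2 epimers)
Conditions: p-TsOH·H2O (0.2 equiv), acetone/H2O 10:1, 0 °C → rt
Reagents that add atoms: water, O
Why: Acid-catalysed enol ether hydrolysis (C-protonation, hydration of the oxocarbenium ion, loss of methanol) unmasks the homologated α-methyl aldehyde; its α-centre may be a mixture because it later becomes the prochiral quaternary carbon, and the hindered secondary silyl ether should survive the mild acid.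

Step 6
Reactants: 7 (3R,4R)-4-{[tert-butyl(dimethyl)silyl]oxy}-2,3-dimethyl-6-(trimethylsilyl)hex-5-ynal; 8 methyl vinyl ketone
Product: 11 4-[(2R,3R)-3-{[tert-butyl(dimethyl)silyl]oxy}pent-4-yn-2-yl]-4-methylcyclohex-2-en-1-one (both C4 epimers), via desilylated aldehyde 9 (not isolated), via keto aldehyde Michael adduct 10 (not isolated)
Conditions: 8 (1.5 equiv), KOH (0.5 equiv), MeOH, 0 °C → rt, then 50 °C
Reagents that add atoms: none
Why: Robinson annulation, in which the aldehyde enolate adds to methyl vinyl ketone (Michael), the methyl ketone then condenses onto the now non-enolisable aldehyde (aldol, dehydration) to give the 4,4-disubstituted cyclohexenone, and methanolic hydroxide removes the alkynyl trimethylsilyl group in the same flask; the quaternary centre forms as both epimers, which converge in step 7.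

Step 7
Reactants: 11 4-[(2R,3R)-3-{[tert-butyl(dimethyl)silyl]oxy}pent-4-yn-2-yl]-4-methylcyclohex-2-en-1-one
Product: 12 4-[(2R,3R)-3-{[tert-butyl(dimethyl)silyl]oxy}pent-4-yn-2-yl]-4-methylcyclohexa-2,5-dien-1-one
Conditions: 2-iodoxybenzoic acid (IBX, 3 equiv), DMSO, 75 °C
Reagents that add atoms: none
Why: IBX dehydrogenation of the enone at its α′,β′ position through the cross-conjugated enol gives the 2,5-dienone, in which the quaternary carbon is no longer stereogenic so both epimers of 11 converge; the alkyne and the silyl ether are inert to the oxidant.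

Step 8
Reactants: 12 4-[(2R,3R)-3-{[tert-butyl(dimethyl)silyl]oxy}pent-4-yn-2-yl]-4-methylcyclohexa-2,5-dien-1-one
Product: 13 4-[(2R,3R)-3-{[tert-butyl(dimethyl)silyl]oxy}-5-iodopent-4-yn-2-yl]-4-methylcyclohexa-2,5-dien-1-one
Conditions: NIS (1.2 equiv), AgNO3 (10 mol %), acetone, rt, dark
Reagents that add atoms: N-iodosuccinimide, O=C1CCC(=O)N1I
Why: Silver-catalysed electrophilic iodination of the terminal alkyne through the silver acetylide, under neutral conditions that leave the dienone alone.

Step 9
Reactants: 13 4-[(2R,3R)-3-{[tert-butyl(dimethyl)silyl]oxy}-5-iodopent-4-yn-2-yl]-4-methylcyclohexa-2,5-dien-1-one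
Product: 14 4-[(2R,3R,4Z)-3-{[tert-butyl(dimethyl)silyl]oxy}-5-iodopent-4-en-2-yl]-4-methylcyclohexa-2,5-dien-1-one
Conditions: KO2CN=NCO2K (dipotassium azodicarboxylate, excess, added in portions), AcOH, MeOH/pyridine, rt, dark
Reagents that add atoms: none
Why: Diimide reduction, a concerted syn transfer of H2 from HN=NH to the iodoalkyne that gives only the Z-iodoalkene without C–I cleavage; the hindered, polarised ring alkenes of the dienone should react much more slowly, so the reagent is dosed until 13 is consumed.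

Step 10
Reactants: 14 4-[(2R,3R,4Z)-3-{[tert-butyl(dimethyl)silyl]oxy}-5-iodopent-4-en-2-yl]-4-methylcyclohexa-2,5-dien-1-one
Product: 15 (4aR,5R,6S)-6-{[tert-butyl(dimethyl)silyl]oxy}-4a,5-dimethyl-5,6-dihydronaphthalen-2(4aH)-one
Conditions: Pd(OAc)2 (10 mol %), PPh3 (30 mol %), Ag2CO3 (2 equiv), MeCN, 70 °C
Reagents that add atoms: none
Why: Mizoroki–Heck cyclisation: zerovalent palladium (from Pd(OAc)2 and PPh3) inserts into the C1–I bond with retention of the Z geometry, the alkenylpalladium adds syn across one enone arm (C1 to C10, Pd to C9), and the palladium enolate epimerises through its O-bound form so that syn β-hydride elimination of the C10 hydrogen restores the C9=C10 alkene, while Ag2CO3 removes iodide and supplies no hydride. The closest known reaction type is the intramolecular Heck desymmetrisation of 4,4-disubstituted cyclohexa-2,5-dienones carrying tethered aryl or alkenyl halides. Ring A is closed in the 6-exo-trig mode. The only new stereocentre, quaternary C5, is fixed by which of the two diastereotopic arms is attacked, and that choice is controlled by the resident C3 and C4 centres of the tether. Because the alkenyl carbon must approach perpendicular to the dienone plane, the spectator arm sits pseudo-axial and the C5 methyl pseudo-equatorial on the forming ring; in the chair-like transition state leading to 15 the bulky C3 silyloxy group is pseudo-equatorial and the C4 methyl pseudo-axial (anti to the spectator arm, facing only the C10 hydrogen), whereas closure onto the other arm would force the silyloxy group pseudo-axial and syn to the spectator arm. The step needs selectivity between the diastereotopic arms and for Heck over reductive closure; the first is secured by the C3/C4 substitution pattern (a matched chiral phosphine can reinforce it) and the second by the absence of a hydride donor.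

Step 11
Reactants: 15 (4aR,5R,6S)-6-{[tert-butyl(dimethyl)silyl]oxy}-4a,5-dimethyl-5,6-dihydronaphthalen-2(4aH)-one
Product: 16 (4aR,5R,6S)-6-{[tert-butyl(dimethyl)silyl]oxy}-4a,5-dimethyl-4,4a,5,6-tetrahydronaphthalen-2(3H)-one
Conditions: [(Ph3P)CuH]6 (0.4 equiv), degassed toluene, H2O (3 equiv), rt; aq. NH4Cl
Reagents that add atoms: none
Why: Copper hydride conjugate reduction, in which the univalent copper hydride should deliver hydride 1,4 to C6 of the disubstituted cross-conjugated enone, because C10 is fully substituted and the 1,6-terminus C2 is shielded by the adjacent silyloxy group, and protonation of the copper enolate gives the dienone.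

Step 12
Reactants: 16 (4aR,5R,6S)-6-{[tert-butyl(dimethyl)silyl]oxy}-4a,5-dimethyl-4,4a,5,6-tetrahydronaphthalen-2(3H)-one; 17 acetone
Product: 18 (4aR,5R,6S)-6-{[tert-butyl(dimethyl)silyl]oxy}-3-(2-hydroxypropan-2-yl)-4a,5-dimethyl-4,4a,5,6-tetrahydronaphthalen-2(3H)-one (both C3 epimers)
Conditions: LiN(i-Pr)2, THF, −78 °C; ZnCl2; 17, −78 → −40 °C; aq. NH4Cl
Reagents that add atoms: none
Why: Directed aldol reaction by kinetic α′-deprotonation at C7 (the only sp3 α-carbon), transmetallation to the zinc enolate to hold the tertiary aldolate against retro-aldol cleavage, and addition to acetone; the C7 configuration is removed in step 13.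

Step 13
Reactants: 18 (4aR,5R,6S)-6-{[tert-butyl(dimethyl)silyl]oxy}-3-(2-hydroxypropan-2-yl)-4a,5-dimethyl-4,4a,5,6-tetrahydronaphthalen-2(3H)-one
Product: 20 (4aR,5R,6S)-6-{[tert-butyl(dimethyl)silyl]oxy}-4a,5-dimethyl-3-(propan-2-ylidene)-4,4a,5,6-tetrahydronaphthalen-2(3H)-one, via tertiary mesylate 19 (not isolated)
Conditions: MsCl, Et3N, DMAP (cat.), CH2Cl2, 0 °C → rt; then DBU, rt
Reagents that add atoms: none
Why: Mesylation of the tertiary aldol hydroxyl (through sulfene) followed by E1cB elimination through the C7 enolate, which can only give the conjugated C7=C11 isopropylidene.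

Step 14
Reactants: 20 (4aR,5R,6S)-6-{[tert-butyl(dimethyl)silyl]oxy}-4a,5-dimethyl-3-(propan-2-ylidene)-4,4a,5,6-tetrahydronaphthalen-2(3H)-one
Product: 21 (4aR,5R,6S)-6-hydroxy-4a,5-dimethyl-3-(propan-2-ylidene)-4,4a,5,6-tetrahydronaphthalen-2(3H)-one
Conditions: HF·pyridine, THF/pyridine, 0 °C → rt
Reagents that add atoms: none
Why: Fluoride-mediated silyl ether cleavage under buffered, weakly acidic conditions that do not enolise the trienone, leaving C3 untouched.

Step 15
Reactants: 22 (S)-2-methylbutan-1-ol
Product: 23 (S)-2-methylbutanal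
Conditions: TEMPO (1 mol %), KBr (10 mol %), NaOCl (1.1 equiv), NaHCO3, CH2Cl2/H2O, 0 °C; used at once
Reagents that add atoms: none
Why: Anelli oxidation (TEMPO-catalysed hypochlorite oxidation through the oxoammonium salt) at 0 °C and buffered pH, conditions under which the α-stereocentre of this aldehyde is expected to survive.

Step 16
Reactants: 23 (S)-2-methylbutanal; 24 triethyl (E)-4-phosphonocrotonate
Product: 25 ethyl (2E,4E,6S)-6-methylocta-2,4-dienoate
Conditions: 24, LiN(SiMe3)2 (0.95 equiv relative to 24), THF, −78 °C; then 23, −78 → 0 °C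
Reagents that add atoms: none
Why: Vinylogous Horner–Wadsworth–Emmons olefination, with the phosphonate anion formed first and no free base left so that the α-stereocentre is not enolised; the stabilised anion should give the new C4=C5 alkene E and keep C2=C3 E.

Step 17
Reactants: 25 ethyl (2E,4E,6S)-6-methylocta-2,4-dienoate
Product: 26 (2E,4E,6S)-6-methylocta-2,4-dienoic acid
Conditions: LiOH·H2O, THF/MeOH/H2O, rt; then 1 M HCl
Reagents that add atoms: lithium hydroxide, [Li+].[OH-]
Why: Ester saponification at room temperature, which should neither deconjugate the dienoate nor touch the remote C6 centre.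

Step 18
Reactants: 21 (4aR,5R,6S)-6-hydroxy-4a,5-dimethyl-3-(propan-2-ylidene)-4,4a,5,6-tetrahydronaphthalen-2(3H)-one; 26 (2E,4E,6S)-6-methylocta-2,4-dienoic acid
Product: 27 (1R,2S,8aR)-1,8a-dimethyl-6-oxo-7-(propan-2-ylidene)-1,2,6,7,8,8a-hexahydronaphthalen-2-yl (2E,4E,6S)-6-methylocta-2,4-dienoate (CNP0215744.1)
Conditions: EDC·HCl (1.5 equiv), DMAP (0.3 equiv), CH2Cl2, 0 °C → rt
Reagents that add atoms: none
Why: Steglich-type carbodiimide esterification of the secondary allylic alcohol, in which only the O–H bond reacts so C3 is retained, under near-neutral conditions chosen to avoid deconjugation of the dienoyl unit and epimerisation at its C6.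

**Compound list**

1 | 3-(trimethylsilyl)prop-2-ynal | C[Si](C)(C)C#CC=O | starting material
2 | (E)-but-2-ene | C/C=C/C | starting material
3 | (3R,4R)-4-methyl-1-(trimethylsilyl)hex-5-en-1-yn-3-ol | C[Si](C)(C)C#C[C@H](O)[C@H](C)C=C | intermediate
4 | tert-butyl(dimethyl){[(3R,4R)-4-methyl-1-(trimethylsilyl)hex-5-en-1-yn-3-yl]oxy}silane | C[Si](C)(C)C#C[C@H](O[Si](C)(C)C(C)(C)C)[C@H](C)C=C | intermediate
5 | (3S,4R)-4-{[tert-butyl(dimethyl)silyl]oxy}-3-methyl-6-(trimethylsilyl)hex-5-yn-2-one | C[Si](C)(C)C#C[C@H](O[Si](C)(C)C(C)(C)C)[C@H](C)C(C)=O | intermediate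
6 | tert-butyl{[(3R,4R)-6-methoxy-4,5-dimethyl-1-(trimethylsilyl)hex-5-en-1-yn-3-yl]oxy}dimethylsilane (E/Z mixture) | C[Si](C)(C)C#C[C@H](O[Si](C)(C)C(C)(C)C)[C@H](C)C(C)=COC | intermediate
7 | (3R,4R)-4-{[tert-butyl(dimethyl)silyl]oxy}-2,3-dimethyl-6-(trimethylsilyl)hex-5-ynal (both C2 epimers) | C[Si](C)(C)C#C[C@H](O[Si](C)(C)C(C)(C)C)[C@H](C)C(C)C=O | intermediate
8 | methyl vinyl ketone (but-3-en-2-one) | CC(=O)C=C | starting material
9 | (3R,4R)-4-{[tert-butyl(dimethyl)silyl]oxy}-2,3-dimethylhex-5-ynal (both C2 epimers, not isolated) | C#C[C@H](O[Si](C)(C)C(C)(C)C)[C@H](C)C(C)C=O | intermediate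
10 | 2-[(2R,3R)-3-{[tert-butyl(dimethyl)silyl]oxy}pent-4-yn-2-yl]-2-methyl-5-oxohexanal (both C2 epimers, not isolated) | C#C[C@H](O[Si](C)(C)C(C)(C)C)[C@H](C)C(C)(C=O)CCC(C)=O | intermediate
11 | 4-[(2R,3R)-3-{[tert-butyl(dimethyl)silyl]oxy}pent-4-yn-2-yl]-4-methylcyclohex-2-en-1-one (both C4 epimers) | C#C[C@H](O[Si](C)(C)C(C)(C)C)[C@H](C)C1(C)CCC(=O)C=C1 | intermediate
12 | 4-[(2R,3R)-3-{[tert-butyl(dimethyl)silyl]oxy}pent-4-yn-2-yl]-4-methylcyclohexa-2,5-dien-1-one | C#C[C@H](O[Si](C)(C)C(C)(C)C)[C@H](C)C1(C)C=CC(=O)C=C1 | intermediate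
13 | 4-[(2R,3R)-3-{[tert-butyl(dimethyl)silyl]oxy}-5-iodopent-4-yn-2-yl]-4-methylcyclohexa-2,5-dien-1-one | IC#C[C@H](O[Si](C)(C)C(C)(C)C)[C@H](C)C1(C)C=CC(=O)C=C1 | intermediate
14 | 4-[(2R,3R,4Z)-3-{[tert-butyl(dimethyl)silyl]oxy}-5-iodopent-4-en-2-yl]-4-methylcyclohexa-2,5-dien-1-one | C[C@@H]([C@@H](O[Si](C)(C)C(C)(C)C)/C=C\I)C1(C)C=CC(=O)C=C1 | intermediate
15 | (4aR,5R,6S)-6-{[tert-butyl(dimethyl)silyl]oxy}-4a,5-dimethyl-5,6-dihydronaphthalen-2(4aH)-one | CC(C)(C)[Si](C)(C)O[C@H]1C=CC2=CC(=O)C=C[C@]2(C)[C@H]1C | intermediate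
16 | (4aR,5R,6S)-6-{[tert-butyl(dimethyl)silyl]oxy}-4a,5-dimethyl-4,4a,5,6-tetrahydronaphthalen-2(3H)-one | CC(C)(C)[Si](C)(C)O[C@H]1C=CC2=CC(=O)CC[C@]2(C)[C@H]1C | intermediate
17 | acetone | CC(C)=O | starting material
18 | (4aR,5R,6S)-6-{[tert-butyl(dimethyl)silyl]oxy}-3-(2-hydroxypropan-2-yl)-4a,5-dimethyl-4,4a,5,6-tetrahydronaphthalen-2(3H)-one (both C3 epimers) | CC(C)(C)[Si](C)(C)O[C@H]1C=CC2=CC(=O)C(C(C)(C)O)C[C@]2(C)[C@H]1C | intermediate
19 | 2-[(4aR,5R,6S)-6-{[tert-butyl(dimethyl)silyl]oxy}-4a,5-dimethyl-2-oxo-2,3,4,4a,5,6-hexahydronaphthalen-3-yl]propan-2-yl methanesulfonate (not isolated) | CC(C)(C)[Si](C)(C)O[C@H]1C=CC2=CC(=O)C(C(C)(C)OS(C)(=O)=O)C[C@]2(C)[C@H]1C | intermediate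
20 | (4aR,5R,6S)-6-{[tert-butyl(dimethyl)silyl]oxy}-4a,5-dimethyl-3-(propan-2-ylidene)-4,4a,5,6-tetrahydronaphthalen-2(3H)-one | CC(C)(C)[Si](C)(C)O[C@H]1C=CC2=CC(=O)C(=C(C)C)C[C@]2(C)[C@H]1C | intermediate
21 | (4aR,5R,6S)-6-hydroxy-4a,5-dimethyl-3-(propan-2-ylidene)-4,4a,5,6-tetrahydronaphthalen-2(3H)-one | O[C@H]1C=CC2=CC(=O)C(=C(C)C)C[C@]2(C)[C@H]1C | intermediate
22 | (S)-2-methylbutan-1-ol | CC[C@H](C)CO | starting material
23 | (S)-2-methylbutanal | CC[C@H](C)C=O | intermediate
24 | triethyl (E)-4-phosphonocrotonate | CCOC(=O)/C=C/CP(=O)(OCC)OCC | starting material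
25 | ethyl (2E,4E,6S)-6-methylocta-2,4-dienoate | CC[C@H](C)/C=C/C=C/C(=O)OCC | intermediate
26 | (2E,4E,6S)-6-methylocta-2,4-dienoic acid | CC[C@H](C)/C=C/C=C/C(=O)O | intermediate
27 | (1R,2S,8aR)-1,8a-dimethyl-6-oxo-7-(propan-2-ylidene)-1,2,6,7,8,8a-hexahydronaphthalen-2-yl (2E,4E,6S)-6-methylocta-2,4-dienoate | CC[C@H](C)/C=C/C=C/C(=O)O[C@H]1C=CC2=CC(=O)C(=C(C)C)C[C@]2(C)[C@H]1C | target

**Step count and risks**

Total step count: 18. Longest linear sequence: 15 (steps 1–14 and 18).

The three steps most likely to fail: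

1. Step 10. The two diastereotopic enone arms may be discriminated only weakly, and the palladium enolate may be protonated or decompose before it epimerises and undergoes β-hydride elimination. The fallback sets out from 14 and comes back at 15. The same C1–C10 bond is closed as a reductive Heck (conjugate-addition) cyclisation with Pd(OAc)2, the BINAP enantiomer that proves matched with the substrate bias, and HCO2Na in DMF at 60 °C. The alkylpalladium is then intercepted by formate-derived hydride and no β-hydride elimination is needed. This should give the cis-fused enone (4aS,5R,6S,8aS)-6-{[tert-butyl(dimethyl)silyl]oxy}-4a,5-dimethyl-4a,5,6,8a-tetrahydronaphthalen-2(1H)-one F1. IBX in DMSO at 70 °C then dehydrogenates C9–C10, the only enolisable α,β-position, to return to 15.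

2. Step 11. Hydride may be delivered in the 1,6-sense to C2 of the linear dienone, or reduction may run on past the C6=C7 alkene. The fallback sets out from 15 and comes back at 18, bypassing 16. A 1,4-hydrosilylation catalysed by (Ph3P)3RhCl with Et3SiH in toluene at 50 °C selects by alkene coordination and sterics and not by electrophilicity. It should give the triethylsilyl dienol ether {[(4aR,5R,6S)-6-{[tert-butyl(dimethyl)silyl]oxy}-4a,5-dimethyl-4,4a,5,6-tetrahydronaphthalen-2-yl]oxy}triethylsilane F2. A Mukaiyama aldol reaction of F2 with acetone (TiCl4, CH2Cl2, −78 °C) then gives 18 directly.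

3. Step 6. Michael addition at the hindered, fully substituted α-carbon may be sluggish, with hydroxide-induced polymerisation of methyl vinyl ketone competing. The fallback sets out from 7 and comes back at 11. Aldehyde 7 is converted with pyrrolidine (toluene, 4 Å molecular sieves, 60 °C) into the Stork enamine 1-[(3R,4R)-4-{[tert-butyl(dimethyl)silyl]oxy}-2,3-dimethyl-6-(trimethylsilyl)hex-1-en-5-yn-1-yl]pyrrolidine F3. F3 adds to methyl vinyl ketone under neutral conditions (dioxane, rt → 60 °C). KOH in MeOH/H2O then hydrolyses the adduct, effects the aldol condensation and removes the alkynyl trimethylsilyl group, giving 11.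

**Further compounds**

F1 | step 10 | (4aS,5R,6S,8aS)-6-{[tert-butyl(dimethyl)silyl]oxy}-4a,5-dimethyl-4a,5,6,8a-tetrahydronaphthalen-2(1H)-one | CC(C)(C)[Si](C)(C)O[C@H]1C=C[C@@H]2CC(=O)C=C[C@]2(C)[C@H]1C
F2 | step 11 | {[(4aR,5R,6S)-6-{[tert-butyl(dimethyl)silyl]oxy}-4a,5-dimethyl-4,4a,5,6-tetrahydronaphthalen-2-yl]oxy}triethylsilane | CC(C)(C)[Si](C)(C)O[C@H]1C=CC2=CC(O[Si](CC)(CC)CC)=CC[C@]2(C)[C@H]1C
F3 | step 6 | 1-[(3R,4R)-4-{[tert-butyl(dimethyl)silyl]oxy}-2,3-dimethyl-6-(trimethylsilyl)hex-1-en-5-yn-1-yl]pyrrolidine (E/Z mixture) | C[Si](C)(C)C#C[C@H](O[Si](C)(C)C(C)(C)C)[C@H](C)C(C)=CN1CCCC1
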